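The route rests on cutting the bond between the ring-A methylene C3 and the quaternary gem-dimethyl carbon C4 of the drimane decalin. C4 with its two methyl groups is read as the Markovnikov carbon of an isopropenyl group, so ring A is closed by a manganese/nickel dual-catalytic intramolecular hydroalkylation: hydrogen-atom transfer to the isopropenyl group and coupling with a primary iodide create the quaternary carbon and the trans-decalin in one operation. The precursor is (R)-carvone alkylated twice at C6, carrying its native isopropenyl group and a 3-iodopropyl chain trans to each other. The carvone carbonyl carbon later becomes C9 and takes up the arylmethyl unit by methylenation and hydroboration/Suzuki coupling.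

Key step: step 3

Assumption: drimane numbering is used for the decalin (C11 = benzylic CH2; carvone numbering before ring A is closed), and methyl 3-bromo-4,5-dihydroxybenzoate is taken as a purchasable compound.

Step 1
Reactants: 1 (R)-(−)-carvone
Product: 3 (5R,6S)-2,6-dimethyl-5-(prop-1-en-2-yl)cyclohex-2-en-1-one (trans-6-methylcarvone), via lithium dienolate 2 (not isolated)
Conditions: LDA, THF, −78 °C; then MeI, −78 → 0 °C
Reagents that add atoms: iodomethane, CI
Why: Kinetic deprotonation of the cross-conjugated enone by LDA takes place at the α′-CH2 (C6) and the dienolate is C-methylated there (ketone enolate alkylation), mainly trans to the isopropenyl group, which is of no consequence because C6 becomes planar again in step 2.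

Step 2
Reactants: 3 trans-6-methylcarvone
Product: 5 (5S,6S)-6-(3-iodopropyl)-2,6-dimethyl-5-(prop-1-en-2-yl)cyclohex-2-en-1-one, via lithium enolate 4 (not isolated)
Conditions: LDA, THF, −78 → 0 °C; then DMPU, I(CH2)3I (excess), −78 °C → rt
Reagents that add atoms: 1,3-diiodopropane, ICCCI
Why: Second ketone enolate alkylation (sequential α′-dialkylation of carvone): the tetrasubstituted enolate is attacked on the face opposite to the neighbouring isopropenyl group, so the iodopropyl chain ends trans and the methyl group cis to it, which sets the quaternary centre (future C10) relative to C5, while the excess of diiodide suppresses double displacement.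

Step 3
Reactants: 5 (5S,6S)-6-(3-iodopropyl)-2,6-dimethyl-5-(prop-1-en-2-yl)cyclohex-2-en-1-one
Product: 7 (4aS,8aS)-2,5,5,8a-tetramethyl-4a,5,6,7,8,8a-hexahydronaphthalen-1(4H)-one, via tertiary radical 6 (not isolated)
Conditions: Mn(dpm)3 (cat., dpm = dipivaloylmethanate), Ni(acac)2 (cat.), PhSiH3, K2CO3, (CF3)2CHOH, ClCH2CH2Cl/propylene carbonate, rt, dilute
Reagents that add atoms: none
Why: Proposed new method: the manganese hydride formed from Mn(dpm)3 and PhSiH3 transfers a hydrogen atom to the terminal CH2 of the isopropenyl group and gives the tertiary C4 radical 6, while low-valent nickel takes up the primary C3–I bond, captures the tertiary radical and forms the C3–C4 bond by reductive elimination from the resulting dialkylnickel. The closest known reaction type is the intermolecular manganese/nickel dual-catalytic Markovnikov hydroalkylation of 1,1-disubstituted olefins with unactivated primary alkyl halides that builds quaternary carbons; the ring-closing mode is the new element. Ring A closes in a formal 6-exo-tet manner (C4 onto C3 with iodide leaving), through a seven-membered nickelacycle that contracts to the cyclohexane. No stereocenter is created, since C4 ends with two methyl groups, and the trans ring fusion follows from the trans arrangement of the isopropenyl and iodopropyl groups fixed at C5 and C10 in 5, both equatorial in the reactive half-chair. The step needs hydrogen-atom transfer to the isopropenyl group and not to the enone, and ring closure in preference to simple reduction or 7-endo radical cyclisation of a free C3 radical; the electron-rich, unhindered 1,1-disubstituted alkene is the kinetically preferred hydrogen-atom acceptor (carvone-type enones survive Mukaiyama-type reactions at the isopropenyl group), and capture of both carbon ends on one nickel centre under dilution should favour closure.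

Step 4
Reactants: 7 (4aS,8aS)-2,5,5,8a-tetramethyl-4a,5,6,7,8,8a-hexahydronaphthalen-1(4H)-one
Product: 8 (4aS,8aS)-2,5,5,8a-tetramethyl-1-methylidene-1,4,4a,5,6,7,8,8a-octahydronaphthalene (drima-7,9(11)-diene)
Conditions: Ph3PCH3Br, KOtBu, toluene, 90 °C
Reagents that add atoms: methyltriphenylphosphonium bromide, C[P+](c1ccccc1)(c1ccccc1)c1ccccc1.[Br-]
Why: Wittig methylenation under forcing conditions for hindered ketones should convert the C9 carbonyl, which cannot enolise towards the quaternary C10, into the exocyclic C9=C11 methylene without touching either stereocenter.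

Step 5
Reactants: 9 methyl 3-bromo-4,5-dihydroxybenzoate
Product: 10 methyl 3-bromo-4,5-bis(methoxymethoxy)benzoate
Conditions: MOMCl, iPr2NEt, CH2Cl2, 0 °C → rt
Reagents that add atoms: chloromethyl methyl ether (MOMCl), COCCl
Why: O-Alkylation of both phenols (MOM protection) masks the catechol, which would otherwise bind boron and palladium in step 6, as base-stable, acid-labile acetals.

Step 6
Reactants: 8 drima-7,9(11)-diene; 10 methyl 3-bromo-4,5-bis(methoxymethoxy)benzoate
Product: 12 methyl 3-{[(1S,4aS,8aS)-2,5,5,8a-tetramethyl-1,4,4a,5,6,7,8,8a-octahydronaphthalen-1-yl]methyl}-4,5-bis(methoxymethoxy)benzoate, via alkylborane 11 (not isolated)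
Conditions: 9-BBN dimer, THF, 0 °C → rt; then 10, Pd(dppf)Cl2 (cat.), aq. K3PO4, DMF, 50 °C
Reagents that add atoms: 9-borabicyclo[3.3.1]nonane (9-BBN-H), B1C2CCCC1CCC2 (its boron and carbons stay in intermediate 11 only)
Why: Hydroboration followed by B-alkyl Suzuki–Miyaura coupling: 9-BBN should add to the exocyclic methylene with boron at C11 and hydrogen at C9 from the α face, opposite to the axial angular methyl on C10, which sets C9 (9α-H, equatorial arylmethyl), and the primary alkylborane then couples with the aryl bromide while the trisubstituted C7=C8 alkene, the ester and the MOM ethers stay untouched.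

Step 7
Reactants: 12 bis-MOM ether of the target
Product: 13 methyl 3,4-dihydroxy-5-{[(1S,4aS,8aS)-2,5,5,8a-tetramethyl-1,4,4a,5,6,7,8,8a-octahydronaphthalen-1-yl]methyl}benzoate (target)
Conditions: 1.25 M HCl in MeOH, rt
Reagents that add atoms: none
Why: Acid-catalysed acetal exchange (MOM cleavage) should release the catechol, methanol as solvent keeping the methyl ester intact and the mild acid leaving the trisubstituted alkene in place.

Compound list
1 | (R)-(−)-carvone | O=C1C(C)=CC[C@@H](C(C)=C)C1 | starting material
2 | lithium dienolate of 1 (O–Li on C1, C1=C6 and C2=C3, carvone numbering) | [Li+].[O-]C1=C[C@H](C(C)=C)CC=C1C | intermediate (not isolated)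
3 | (5R,6S)-2,6-dimethyl-5-(prop-1-en-2-yl)cyclohex-2-en-1-one (trans-6-methylcarvone; any 6-epimer is carried along) | O=C1C(C)=CC[C@@H](C(C)=C)[C@@H]1C | intermediate
4 | lithium enolate of 3 (O–Li on C1, C1=C6 bearing the new methyl group) | [Li+].[O-]C1=C(C)[C@H](C(C)=C)CC=C1C | intermediate (not isolated)
5 | (5S,6S)-6-(3-iodopropyl)-2,6-dimethyl-5-(prop-1-en-2-yl)cyclohex-2-en-1-one | O=C1C(C)=CC[C@@H](C(C)=C)[C@@]1(CCCI)C | intermediate
6 | 2-[(1S,2S)-2-(3-iodopropyl)-2,4-dimethyl-3-oxocyclohex-4-en-1-yl]propan-2-yl radical | O=C1C(C)=CC[C@@H]([C](C)C)[C@@]1(CCCI)C | intermediate (not isolated)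
7 | (4aS,8aS)-2,5,5,8a-tetramethyl-4a,5,6,7,8,8a-hexahydronaphthalen-1(4H)-one (11-nordrim-7-en-9-one) | O=C1C(C)=CC[C@H]2C(C)(C)CCC[C@]12C | intermediate
8 | (4aS,8aS)-2,5,5,8a-tetramethyl-1-methylidene-1,4,4a,5,6,7,8,8a-octahydronaphthalene (drima-7,9(11)-diene) | C=C1C(C)=CC[C@H]2C(C)(C)CCC[C@]12C | intermediate
9 | methyl 3-bromo-4,5-dihydroxybenzoate | COC(=O)c1cc(O)c(O)c(Br)c1 | starting material
10 | methyl 3-bromo-4,5-bis(methoxymethoxy)benzoate | COC(=O)c1cc(OCOC)c(OCOC)c(Br)c1 | intermediate
11 | 9-{[(1S,4aS,8aR)-2,5,5,8a-tetramethyl-1,4,4a,5,6,7,8,8a-octahydronaphthalen-1-yl]methyl}-9-borabicyclo[3.3.1]nonane | B1(C[C@H]3C(C)=CC[C@H]4C(C)(C)CCC[C@]34C)C2CCCC1CCC2 | intermediate (not isolated)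
12 | methyl 3-{[(1S,4aS,8aS)-2,5,5,8a-tetramethyl-1,4,4a,5,6,7,8,8a-octahydronaphthalen-1-yl]methyl}-4,5-bis(methoxymethoxy)benzoate | COC(=O)c1cc(OCOC)c(OCOC)c(C[C@H]2C(C)=CC[C@H]3C(C)(C)CCC[C@]23C)c1 | intermediate
13 | methyl 3,4-dihydroxy-5-{[(1S,4aS,8aS)-2,5,5,8a-tetramethyl-1,4,4a,5,6,7,8,8a-octahydronaphthalen-1-yl]methyl}benzoate | COC(=O)c1cc(O)c(O)c(C[C@H]2C(C)=CC[C@H]3C(C)(C)CCC[C@]23C)c1 | target

Total step count: 7. Longest linear sequence: 6 steps (steps 1, 2, 3, 4, 6, 7 from (R)-carvone).

Steps most likely to fail

Step 3 (Proposed new method). The tertiary radical may be quenched to the isopropyl compound, or the iodide reduced, before nickel joins the two carbon ends, and hydrogen-atom transfer may stray to the enone. The fallback uses known chemistry and forms the same C3–C4 bond by an iron-mediated reductive olefin coupling. It sets out from 3 (through its enolate 4): alkylation with methyl 2-(bromomethyl)acrylate (THF, −78 °C) should give methyl 2-{[(1S,6S)-1,3-dimethyl-2-oxo-6-(prop-1-en-2-yl)cyclohex-3-en-1-yl]methyl}prop-2-enoate F1. Fe(acac)3 and PhSiH3 in EtOH/ethylene glycol at 60 °C then generate the same tertiary C4 radical, which should add 6-endo-trig to the CH2 terminus of the acrylate (hydrogen-atom-transfer-initiated Giese cyclisation) to give methyl (4aS,8aS)-4,4,7,8a-tetramethyl-8-oxo-1,2,3,4,4a,5,8,8a-octahydronaphthalene-2-carboxylate F2 as C2 epimers. Saponification (LiOH, THF/H2O) should give (4aS,8aS)-4,4,7,8a-tetramethyl-8-oxo-1,2,3,4,4a,5,8,8a-octahydronaphthalene-2-carboxylic acid F3. Photocatalytic hydrodecarboxylation (9-mesityl-10-methylacridinium tetrafluoroborate, PhSSPh, iPr2NEt, CF3CH2OH, blue light) removes the carboxyl group and comes back to the route at 7.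

Step 6. Hydroboration may show poor facial selectivity at C9, and transmetalation of the β-branched alkylborane to the ortho-substituted arylpalladium may be so slow that protodeboronation takes over. The fallback sets out from 11: oxidation (NaBO3·4H2O, THF/H2O) should give [(1S,4aS,8aS)-2,5,5,8a-tetramethyl-1,4,4a,5,6,7,8,8a-octahydronaphthalen-1-yl]methanol (drimenol) F4, at which stage a C9 epimer can be removed by chromatography. Appel iodination (PPh3, I2, imidazole, CH2Cl2) should give (1S,4aS,8aS)-1-(iodomethyl)-2,5,5,8a-tetramethyl-1,4,4a,5,6,7,8,8a-octahydronaphthalene (drimenyl iodide) F5. Zinc insertion (Zn dust, LiCl, THF, 40 °C) should give drimenylzinc iodide F6, and Negishi coupling with 10 (Pd(OAc)2, SPhos, THF, 50 °C) comes back to the route at 12.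

Step 2. C-Alkylation of the hindered tetrasubstituted enolate by an unactivated primary iodide may be slow, letting proton transfer, O-alkylation or double displacement on the diiodide compete. The fallback sets out from 3 (through its enolate 4): allylation with allyl bromide (THF, −78 °C → rt), a reliable alkylation that also enters trans to the isopropenyl group, should give (5S,6S)-2,6-dimethyl-6-(prop-2-en-1-yl)-5-(prop-1-en-2-yl)cyclohex-2-en-1-one F7. Disiamylborane (THF, 0 °C) should hydroborate the monosubstituted allyl alkene in preference to the 1,1-disubstituted isopropenyl group and the hindered ketone, giving (5S,6S)-6-{3-[bis(3-methylbutan-2-yl)boranyl]propyl}-2,6-dimethyl-5-(prop-1-en-2-yl)cyclohex-2-en-1-one F8. Iodination of the primary boron–carbon bond (I2, NaOMe, MeOH, 0 °C) comes back to the route at 5.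

Further compounds
F1 | step 3 | methyl 2-{[(1S,6S)-1,3-dimethyl-2-oxo-6-(prop-1-en-2-yl)cyclohex-3-en-1-yl]methyl}prop-2-enoate | O=C1C(C)=CC[C@@H](C(C)=C)[C@@]1(CC(=C)C(=O)OC)C
F2 | step 3 | methyl (4aS,8aS)-4,4,7,8a-tetramethyl-8-oxo-1,2,3,4,4a,5,8,8a-octahydronaphthalene-2-carboxylate (C2 epimers) | O=C1C(C)=CC[C@H]2C(C)(C)CC(C(=O)OC)C[C@]12C
F3 | step 3 | (4aS,8aS)-4,4,7,8a-tetramethyl-8-oxo-1,2,3,4,4a,5,8,8a-octahydronaphthalene-2-carboxylic acid (C2 epimers) | O=C1C(C)=CC[C@H]2C(C)(C)CC(C(=O)O)C[C@]12C
F4 | step 6 | [(1S,4aS,8aS)-2,5,5,8a-tetramethyl-1,4,4a,5,6,7,8,8a-octahydronaphthalen-1-yl]methanol (drimenol) | OC[C@H]1C(C)=CC[C@H]2C(C)(C)CCC[C@]12C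
F5 | step 6 | (1S,4aS,8aS)-1-(iodomethyl)-2,5,5,8a-tetramethyl-1,4,4a,5,6,7,8,8a-octahydronaphthalene (drimenyl iodide) | IC[C@H]1C(C)=CC[C@H]2C(C)(C)CCC[C@]12C
F6 | step 6 | {[(1S,4aS,8aS)-2,5,5,8a-tetramethyl-1,4,4a,5,6,7,8,8a-octahydronaphthalen-1-yl]methyl}zinc iodide | I[Zn]C[C@H]1C(C)=CC[C@H]2C(C)(C)CCC[C@]12C
F7 | step 2 | (5S,6S)-2,6-dimethyl-6-(prop-2-en-1-yl)-5-(prop-1-en-2-yl)cyclohex-2-en-1-one | O=C1C(C)=CC[C@@H](C(C)=C)[C@@]1(CC=C)C
F8 | step 2 | (5S,6S)-6-{3-[bis(3-methylbutan-2-yl)boranyl]propyl}-2,6-dimethyl-5-(prop-1-en-2-yl)cyclohex-2-en-1-one | O=C1C(C)=CC[C@@H](C(C)=C)[C@@]1(CCCB(C(C)C(C)C)C(C)C(C)C)C
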